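**Retrosynthetic overview**
1. The oxirane is made last: LiCH2Cl adds (Felkin–Anh) to a C4 acetyl group, itself unmasked from the carvone isopropenyl group by ozonolysis.
2. The C2 isobutyrate and the side-chain carbinol come from one Evans–Tishchenko reduction of a β-hydroxy ketone; the cyclopentane is closed by a C2–C3 5-exo aldol.
3. Key bond C1–C7a: light-driven acridinium/chromium allylic C–H allylation of a 2-methylcyclohex-2-enyl ester with 2,2-dimethoxyacetaldehyde, which also moves the alkene exocyclic; the C1 ester is then set by Mitsunobu inversion.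
4. The cyclohexane is bought as (S)-carvone: α′-propargylation, epoxidation, Wharton transposition, esterification with a lactic-acid-derived acid.
5. Ring order: cyclohexane (carvone) → cyclopentane (aldol) → oxirane.

Assumption: (R)-2-methylbutanoic acid (13) and (S)-2-acetoxypropanoyl chloride (1, from L-lactic acid) are bought as single enantiomers.
Locants: bicyclic compounds use octahydroindene numbering (C1–C3, C3a, C4–C7, C7a); α is the face of H-7a; monocyclic intermediates use cyclohexene numbering with the carbinol/ester carbon as C1. The SMILES strings are definitive for configuration.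

Step 1
Reactants: 1 (S)-2-acetoxypropanoyl chloride
Product: 2 (S)-3-acetoxybutan-2-one
Conditions: MeMgBr (1.05 equiv), Fe(acac)3 (3 mol %), THF, −78 °C
Reagents that add atoms: methylmagnesium bromide, C[Mg]Br
Why: Iron-catalysed acylation of a Grignard reagent (Kumada-type) stops at the ketone and at −78 °C leaves the acetate and the lactate stereocentre untouched.

Step 2
Reactants: 2 (S)-3-acetoxybutan-2-one
Product: 3 tert-butyl (S,E)-4-acetoxy-3-methylpent-2-enoate
Conditions: Ph3P=CHCO2t-Bu, toluene, 90 °C
Reagents that add atoms: tert-butyl (triphenylphosphoranylidene)acetate, CC(C)(C)OC(=O)C=P(c1ccccc1)(c1ccccc1)c1ccccc1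
Why: Wittig olefination with a stabilised ylide puts the ester trans to the larger CH(OAc)CH3 group (E) under neutral conditions that do not epimerise the α-acetoxy centre.

Step 3
Reactants: 3 tert-butyl (S,E)-4-acetoxy-3-methylpent-2-enoate
Product: 4 (S,E)-4-acetoxy-3-methylpent-2-enoic acid
Conditions: TFA, CH2Cl2, 0 °C → rt
Reagents that add atoms: none
Why: Acidolysis of the tert-butyl ester (E1 loss of isobutene) spares the acetate and the alkene geometry.

Step 4
Reactants: 5 (S)-(+)-carvone
Product: 7 (5S,6R)-2-methyl-5-(prop-1-en-2-yl)-6-(prop-2-yn-1-yl)cyclohex-2-en-1-one (propargyl trans to isopropenyl), via lithium dienolate 6 (not isolated)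
Conditions: LDA, THF, −78 °C; propargyl bromide, −78 → −20 °C
Reagents that add atoms: propargyl bromide (3-bromoprop-1-yne), C#CCBr
Why: Kinetic α′-deprotonation and enolate alkylation anti to the neighbouring isopropenyl group gives the 5,6-trans product, which is also the thermodynamic epimer.

Step 5
Reactants: 7 trans-6-propargylcarvone
Product: 8 2,3-epoxide of 7 (epoxide oxygen trans to isopropenyl and cis to propargyl)
Conditions: 30 % H2O2, NaOH (cat.), MeOH, 0 °C
Reagents that add atoms: hydrogen peroxide, OO
Why: Weitz–Scheffer nucleophilic epoxidation, in which hydroperoxide adds axially to C3 anti to the C5 isopropenyl group, as known for carvone itself.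

Step 6
Reactants: 8 epoxy ketone
Product: 10 2-methyl-4-propargyl-5-isopropenylcyclohex-2-en-1-ol (OH trans to isopropenyl and propargyl trans to isopropenyl), via epoxy hydrazone 9 (not isolated)
Conditions: N2H4·H2O, AcOH (cat.), MeOH, 0 °C → rt
Reagents that add atoms: none
Why: Wharton transposition, in which the C–O bond of the former β-carbon is kept (so the carbinol stays trans to isopropenyl) and the alkene moves next to the propargyl-bearing carbon.

Step 7
Reactants: 10 allylic alcohol; 4 (S,E)-4-acetoxy-3-methylpent-2-enoic acid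
Product: 11 (S,E)-4-acetoxy-3-methylpent-2-enoate ester of 10
Conditions: DCC, DMAP (cat.), CH2Cl2, 0 °C → rt
Reagents that add atoms: none
Why: Steglich esterification acylates the axial allylic alcohol with retention at both stereocentres.

Step 8
Reactants: 11 allylic ester
Product: 12 ester 11 transformed at the ring alkene: C2 methylidene and C3 (1-hydroxy-2,2-dimethoxyethyl) group (new C3 chain trans to the C4 propargyl group and on the face opposite to the C1 ester; carbinol anti to C4)
Conditions: (MeO)2CHCHO (5 equiv), 9-mesityl-10-methylacridinium perchlorate (5 mol %), CrCl2 (10 mol %), Mg(ClO4)2 (1 equiv), CH2Cl2, 430 nm LEDs, rt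
Reagents that add atoms: 2,2-dimethoxyacetaldehyde, COC(OC)C=O
Why: Proposed new method: the excited acridinium oxidises the trisubstituted ring alkene (the most easily oxidised π-bond; isopropenyl, alkyne and enoate lie higher) to its radical cation, loss of a methyl proton gives the allyl radical, Cr(II) traps it at the CH2 terminus, and the allyl–Cr(III) adds to the aldehyde at ring carbon C3 through a Zimmerman–Traxler chair on the face anti to the pseudoaxial C1 ester, which sets C3 trans to the C4 side chain, gives the anti carbinol and leaves the exocyclic methylene (a formal carbonyl-ene reaction), while the acridine radical returns Cr(III) to Cr(II); the closest known chemistry is the photoredox/chromium allylation of aldehydes with simple alkenes by allylic C–H activation and the Nozaki–Hiyama–Kishi allylation, not yet shown on a functionalised 2-methylcyclohexenyl ester used as limiting partner with methyl deprotonation and attack at a ring carbon.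

Step 9
Reactants: 12 homoallylic alcohol; 13 (R)-2-methylbutanoic acid
Product: 14 (R)-2-methylbutanoate of the C3 side-chain carbinol with inverted carbinol configuration
Conditions: PPh3, DIAD, toluene, 0 °C → rt
Reagents that add atoms: none
Why: Mitsunobu esterification goes by SN2 inversion, turning the anti alcohol from step 8 into the configuration required at C1 of the target while installing the ester.

Step 10
Reactants: 14 alkyne acetal
Product: 17 trans-fused octahydroindene: 1β-[(R)-2-methylbutanoyloxy] 2α-hydroxy 3β-acetyl 4β-isopropenyl 6α-acyloxy 7-methylidene (3a-H β and 7a-H α), via methyl ketone 15 (not isolated), via keto aldehyde 16 (not isolated)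
Conditions: (IPr)AuCl/AgSbF6 (2 mol %), dioxane–H2O, 60 °C; then 1 M HCl, THF, 0 °C → rt
Reagents that add atoms: water, O
Why: Gold-catalysed Markovnikov alkyne hydration, acetal hydrolysis and acid-catalysed 5-exo aldol through the more substituted ketone enol; under these reversible conditions 2-OH ends trans to both neighbours and the epimerisable acetyl group trans to 2-OH and to C4, and acid avoids base enolisation of the α-acyloxy aldehyde.

Step 11
Reactants: 17 β-hydroxy ketone
Product: 18 2α-isobutyrate with a free (S)-1-hydroxyethyl group at C3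
Conditions: i-PrCHO (6 equiv), SmI2 (30 mol %), THF, −10 °C
Reagents that add atoms: isobutyraldehyde (2-methylpropanal), CC(C)C=O
Why: Evans–Tishchenko reduction, in which the samarium-bound hemiacetal of the C2 hydroxyl and isobutyraldehyde delivers hydride through a chair transition state to give the 1,3-anti alcohol and leaves the isobutyrate on O-2.

Step 12
Reactants: 18 alcohol
Product: 19 acetate of 18 (3β-[(S)-1-acetoxyethyl])
Conditions: Ac2O, pyridine, DMAP (cat.), 0 °C → rt
Reagents that add atoms: acetic anhydride, CC(=O)OC(C)=O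
Why: Standard acylation of the only free hydroxyl.

Step 13
Reactants: 19 tetraester with isopropenyl group
Product: 20 4β-acetyl compound
Conditions: O3 (1 equiv, Sudan Red endpoint), CH2Cl2/MeOH, −78 °C; then Me2S
Reagents that add atoms: ozone, [O-][O+]=O
Why: Ozonolysis with one equivalent cleaves the electron-rich, unhindered isopropenyl group, whereas the exocyclic methylene is deactivated by the allylic ester and flanked by two substituted carbons and the enoate is electron-poor.

Step 14
Reactants: 20 methyl ketone
Product: 22 CNP0115861.1, via chlorohydrin alkoxide 21 (not isolated)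
Conditions: ICH2Cl (1.5 equiv), MeLi·LiBr (1.4 equiv), THF, −78 °C → rt
Reagents that add atoms: chloroiodomethane, ClCI
Why: Chloromethyllithium made in the presence of the substrate adds to the only ketone faster than to esters at −78 °C under Felkin–Anh control from C4 (ring-fusion side as large group), which predicts the target configuration at the quaternary carbon, and the chlorohydrin alkoxide closes to the oxirane on warming (intramolecular Williamson).

**Compound list**
1 | (S)-2-acetoxypropanoyl chloride | C[C@H](OC(C)=O)C(Cl)=O | starting material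
2 | (S)-3-acetoxybutan-2-one | C[C@H](OC(C)=O)C(C)=O | intermediate
3 | tert-butyl (S,E)-4-acetoxy-3-methylpent-2-enoate | CC(C)(C)OC(=O)/C=C(\C)[C@H](C)OC(C)=O | intermediate
4 | (S,E)-4-acetoxy-3-methylpent-2-enoic acid | OC(=O)/C=C(\C)[C@H](C)OC(C)=O | intermediate
5 | (S)-(+)-carvone | CC1=CC[C@@H](CC1=O)C(C)=C | starting material
6 | lithium cross-conjugated dienolate of 5 | CC1=CC[C@H](C(C)=C)C=C1O[Li] | intermediate
7 | (5S,6R)-2-methyl-5-(prop-1-en-2-yl)-6-(prop-2-yn-1-yl)cyclohex-2-en-1-one | CC1=CC[C@H](C(C)=C)[C@@H](CC#C)C1=O | intermediate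
8 | 2,3-epoxide of 7, oxygen trans to isopropenyl | C[C@]12O[C@H]1C[C@H](C(C)=C)[C@@H](CC#C)C2=O | intermediate
9 | hydrazone of 8 | C[C@]12O[C@H]1C[C@H](C(C)=C)[C@@H](CC#C)C2=NN | intermediate
10 | 2-methyl-4-propargyl-5-isopropenylcyclohex-2-en-1-ol, OH and propargyl both trans to isopropenyl | CC1=C[C@H](CC#C)[C@@H](C(C)=C)C[C@@H]1O | intermediate
11 | ester of 10 with 4 | CC1=C[C@H](CC#C)[C@@H](C(C)=C)C[C@@H]1OC(=O)/C=C(\C)[C@H](C)OC(C)=O | intermediate
12 | 2-methylidene-3-(1-hydroxy-2,2-dimethoxyethyl) analogue of 11, anti carbinol | C=C1[C@@H]([C@H](O)C(OC)OC)[C@H](CC#C)[C@@H](C(C)=C)C[C@@H]1OC(=O)/C=C(\C)[C@H](C)OC(C)=O | intermediate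
13 | (R)-2-methylbutanoic acid | CC[C@@H](C)C(=O)O | starting material
14 | (R)-2-methylbutanoate of 12 with inverted carbinol | C=C1[C@@H]([C@@H](OC(=O)[C@H](C)CC)C(OC)OC)[C@H](CC#C)[C@@H](C(C)=C)C[C@@H]1OC(=O)/C=C(\C)[C@H](C)OC(C)=O | intermediate
15 | 2-oxopropyl (methyl ketone) analogue of 14 | C=C1[C@@H]([C@@H](OC(=O)[C@H](C)CC)C(OC)OC)[C@H](CC(C)=O)[C@@H](C(C)=C)C[C@@H]1OC(=O)/C=C(\C)[C@H](C)OC(C)=O | intermediate
16 | keto aldehyde from 15 | C=C1[C@@H]([C@@H](OC(=O)[C@H](C)CC)C=O)[C@H](CC(C)=O)[C@@H](C(C)=C)C[C@@H]1OC(=O)/C=C(\C)[C@H](C)OC(C)=O | intermediate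
17 | trans-octahydroindene: 1β-(R)-2-methylbutanoate, 2α-OH, 3β-acetyl, 4β-isopropenyl, 6α-ester, 7-methylidene | C=C1[C@H]2[C@@H](OC(=O)[C@H](C)CC)[C@H](O)[C@@H](C(C)=O)[C@@H]2[C@@H](C(C)=C)C[C@@H]1OC(=O)/C=C(\C)[C@H](C)OC(C)=O | intermediate
18 | 2α-isobutyrate, 3β-[(S)-1-hydroxyethyl] | C=C1[C@H]2[C@@H](OC(=O)[C@H](C)CC)[C@H](OC(=O)C(C)C)[C@@H]([C@H](C)O)[C@@H]2[C@@H](C(C)=C)C[C@@H]1OC(=O)/C=C(\C)[C@H](C)OC(C)=O | intermediate
19 | 3β-[(S)-1-acetoxyethyl], 4β-isopropenyl tetraester | C=C1[C@H]2[C@@H](OC(=O)[C@H](C)CC)[C@H](OC(=O)C(C)C)[C@@H]([C@H](C)OC(C)=O)[C@@H]2[C@@H](C(C)=C)C[C@@H]1OC(=O)/C=C(\C)[C@H](C)OC(C)=O | intermediate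
20 | 4β-acetyl tetraester | C=C1[C@H]2[C@@H](OC(=O)[C@H](C)CC)[C@H](OC(=O)C(C)C)[C@@H]([C@H](C)OC(C)=O)[C@@H]2[C@@H](C(C)=O)C[C@@H]1OC(=O)/C=C(\C)[C@H](C)OC(C)=O | intermediate
21 | lithium alkoxide of the C4 (1-chloro-2-hydroxypropan-2-yl) chlorohydrin | C=C1[C@H]2[C@@H](OC(=O)[C@H](C)CC)[C@H](OC(=O)C(C)C)[C@@H]([C@H](C)OC(C)=O)[C@@H]2[C@@H]([C@](O[Li])(C)CCl)C[C@@H]1OC(=O)/C=C(\C)[C@H](C)OC(C)=O | intermediate
22 | CNP0115861.1: 1β-(R)-2-methylbutanoate, 2α-isobutyrate, 3β-[(S)-1-acetoxyethyl], 4β-[(R)-2-methyloxiran-2-yl], 6α-[(S,E)-4-acetoxy-3-methylpent-2-enoate], 7-methylidene trans-octahydroindene | C=C1[C@H]2[C@@H](OC(=O)[C@H](C)CC)[C@H](OC(=O)C(C)C)[C@@H]([C@H](C)OC(C)=O)[C@@H]2[C@@H]([C@]2(C)CO2)C[C@@H]1OC(=O)/C=C(\C)[C@H](C)OC(C)=O | target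

**Step count**
Total: 14 steps (3 for acid 4, 11 from carvone). Longest linear sequence: 11 steps (5 → 22).

**Three steps most likely to fail**

Step 8 (the proposed new step). Risks: the allylic ester raises the oxidation potential of the ring alkene; the radical cation may lose a ring proton instead of a methyl proton; the isopropenyl group may compete. Fallback, from 11 back to 12 with known reactions: Schenck ene photooxygenation of 11 (O2, tetraphenylporphyrin, visible light, CH2Cl2, 0 °C), selective for the trisubstituted alkene, gives the allylic hydroperoxide F1 (OOH on ring carbon C3, methylidene at C2). It is reduced in the same flask with PPh3 to the allylic alcohol F2. Appel bromination (CBr4, PPh3) with allylic transposition gives the primary allylic bromide F3 (BrCH2 on C2, ring alkene restored). A stoichiometric Nozaki–Hiyama–Kishi allylation (CrCl2, 2,2-dimethoxyacetaldehyde, THF) passes through the same allylchromium(III) species and the same chair transition state and returns to 12. The regioisomers of the ene step would have to be separated.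

Step 9 (Mitsunobu inversion). Risk: the carbinol is flanked by a branched ring carbon and an acetal carbon, so SN2 may be slow and elimination may compete. Fallback, from 12 back to 14: the alcohol is converted into the triflate F4 (Tf2O, pyridine, CH2Cl2, −30 °C), which is displaced with inversion by cesium (R)-2-methylbutanoate F5 (made from 13 and Cs2CO3) with 18-crown-6 in toluene, giving 14.

Step 14 (oxirane formation). Risks: the carbenoid must choose one ketone over four esters, and Felkin–Anh selectivity at the acetyl group may be modest. Fallback, from 18 back to 22, which also removes step 13: the free side-chain hydroxyl of 18 lies on the same face as the isopropenyl group and is used for a hydroxyl-directed epoxidation (VO(acac)2, t-BuOOH, CH2Cl2, 0 °C) to give the epoxy alcohol F6. Acetylation (Ac2O, pyridine, DMAP) then gives 22. The facial selectivity of this directed epoxidation would have to be checked.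

Step 10 is also sensitive (dehydration of the aldol, epimerisation next to the aldehyde); the acid-only conditions were chosen for that reason.

Further compounds
F1 | step 8 | allylic hydroperoxide: 3-hydroperoxy-2-methylidene analogue of 11 | C=C1[C@@H](OO)[C@H](CC#C)[C@@H](C(C)=C)C[C@@H]1OC(=O)/C=C(\C)[C@H](C)OC(C)=O
F2 | step 8 | allylic alcohol: 3-hydroxy-2-methylidene analogue of 11 | C=C1[C@@H](O)[C@H](CC#C)[C@@H](C(C)=C)C[C@@H]1OC(=O)/C=C(\C)[C@H](C)OC(C)=O
F3 | step 8 | primary allylic bromide: 2-(bromomethyl) analogue of 11 | BrCC1=C[C@H](CC#C)[C@@H](C(C)=C)C[C@@H]1OC(=O)/C=C(\C)[C@H](C)OC(C)=O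
F4 | step 9 | trifluoromethanesulfonate of 12 | C=C1[C@@H]([C@H](OS(=O)(=O)C(F)(F)F)C(OC)OC)[C@H](CC#C)[C@@H](C(C)=C)C[C@@H]1OC(=O)/C=C(\C)[C@H](C)OC(C)=O
F5 | step 9 | cesium (R)-2-methylbutanoate | CC[C@@H](C)C(=O)[O-].[Cs+]
F6 | step 14 | epoxy alcohol: 4β-[(R)-2-methyloxiran-2-yl] analogue of 18 | C=C1[C@H]2[C@@H](OC(=O)[C@H](C)CC)[C@H](OC(=O)C(C)C)[C@@H]([C@H](C)O)[C@@H]2[C@@H]([C@]2(C)CO2)C[C@@H]1OC(=O)/C=C(\C)[C@H](C)OC(C)=O
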